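**Retrosynthetic overview**
1. Target 35 comes from diol 31. The butenolide is made last from a 3-furyl group (singlet oxygen, then NaBH4). The (Z)-hydroxymethyl alkene and the (R)-carbinol come from reductive opening of an α,β-unsaturated δ-lactone, a temporary ring made by ring-closing metathesis and joined to the decalin by Negishi coupling of iodide 23 with iodolactone 28.
2. Decalin 23 comes from the 6-oxo compounds 15/17. The temporary C-6 ketone lets C-5 settle trans, serves for the resolution by catalyst-controlled reduction, and is then removed (Barton–McCombie).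
3. Key disconnection: ring B is built onto ring A from alkenyllithium 11 (C-5=C-10 of ring A) and cyclobutenone 10 (C-6 to C-9). 1,2-Addition makes C-5–C-6; oxy-anion-driven 4π opening and 6π closure make C-9–C-10 and the quaternary C-10.
4. Enabling feature: in ring B the carbons C-6, C-7, C-8 (methyl) and C-9 (side chain) form one chain on the C-5–C-10 edge of ring A, with the C-8=C-9 alkene β,γ to C-6. With an oxygen on C-6 this chain is the ring-opened form of a 3-methyl-4-alkylcyclobut-2-enone, and C-5=C-10 is the terminal double bond of a 3-oxidohexatriene.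
5. Order of ring formation: ring A is bought (2,2,6-trimethylcyclohexanone); the cyclobutenone is a temporary four-membered ring (steps 3–4); ring B (step 5); the δ-lactone (step 14, opened in step 17); the butenolide from the furan last (steps 18–19).

Key step: step 5

**Remarks**
- Labdane-type locants are used for the decalin in the comments: C-4 carries the gem-dimethyl group, C-5 is the ring-fusion CH, C-10 the ring-fusion quaternary carbon, C-8=C-9 the alkene with the side chain on C-9. Ring A is C-1 to C-5 plus C-10, ring B is C-5 to C-10, and α is the face opposite the C-10 methyl.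
- The electrocyclisation in step 5 has no absolute control, so 15 and 17 are racemic and are marked (±). Their names (starred descriptors) and SMILES show the enantiomer of the series that leads to the target. The absolute configuration of the decalin is fixed in step 7.
- Compounds 1, 2, 4, 6 (as a solution in hexanes) and 24 are assumed to be commercially available.

**Route**

Step 1
Reactants: 1 2,2,6-trimethylcyclohexanone; 2 2,4,6-triisopropylbenzenesulfonohydrazide
Product: 3 2,4,6-triisopropylbenzenesulfonylhydrazone of 2,2,6-trimethylcyclohexanone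
Conditions: conc. HCl (cat.), MeOH, 23 °C
Reagents that add atoms: none
Why: Acid-catalysed condensation of the hindered ketone with the arenesulfonyl hydrazide should give the hydrazone with the N–N bond syn to C-6 (away from the gem-dimethyl carbon), the only α-carbon that carries hydrogen and the one the Shapiro reaction must deprotonate.

Step 2
Reactants: 4 4-(benzyloxy)butanoic acid
Product: 5 4-(benzyloxy)butanoyl chloride
Conditions: (COCl)2, DMF (cat.), CH2Cl2, 0 → 23 °C
Reagents that add atoms: oxalyl chloride, ClC(=O)C(=O)Cl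
Why: Vilsmeier-type activation by (COCl)2/DMF converts the acid into the acid chloride under conditions that leave the benzyl ether untouched.

Step 3
Reactants: 5 4-(benzyloxy)butanoyl chloride; 6 ethoxyacetylene
Product: 8 (±)-4-[2-(benzyloxy)ethyl]-3-ethoxycyclobut-2-en-1-one, via ketene 7 (not isolated)
Conditions: Et3N, 6 (3 equiv), Et2O, slow addition of 5, 0 → 23 °C
Reagents that add atoms: none
Why: Dehydrochlorination gives the monoalkylketene 7, which the electron-rich alkynyl ether traps in a thermal [2+2] cycloaddition faster than it dimerises, the nucleophilic CH terminus of the alkyne bonding to the ketene carbonyl carbon so that the 3-ethoxy-4-alkyl cyclobutenone results (racemic; its stereocentre is erased in step 5).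

Step 4
Reactants: 8 (±)-4-[2-(benzyloxy)ethyl]-3-ethoxycyclobut-2-en-1-one
Product: 10 (±)-4-[2-(benzyloxy)ethyl]-3-methylcyclobut-2-en-1-one, via lithium alkoxide 9 (not isolated)
Conditions: MeLi, THF, −78 °C; then 1 M HCl, 0 → 23 °C
Reagents that add atoms: methyllithium, [Li]C; water, O
Why: Stork–Danheiser transposition of the vinylogous ester: MeLi adds 1,2 to the carbonyl, and acid hydrolysis of the enol ether with loss of water from the β-hydroxy ketone moves the carbonyl to the former C-3, which puts the new methyl on the alkene carbon next to the chain-bearing sp3 carbon.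

Step 5
Reactants: 3 2,4,6-triisopropylbenzenesulfonylhydrazone of 2,2,6-trimethylcyclohexanone; 10 (±)-4-[2-(benzyloxy)ethyl]-3-methylcyclobut-2-en-1-one
Product: 15 (±)-(1S*,4aS*,8aR*)-1-[2-(benzyloxy)ethyl]-2,5,5,8a-tetramethyl-4a,5,6,7,8,8a-hexahydronaphthalen-4(1H)-one, via vinyllithium 11 (not isolated), via lithium cyclobutenolate 12 (not isolated), via lithium trienolate 13 (not isolated), via lithium dienolate 14 (not isolated)
Conditions: n-BuLi (2.05 equiv), THF–TMEDA, −78 → 0 °C; then 10, −78 → 23 °C (50 °C if the ring closure lags); sat. aq NH4Cl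
Reagents that add atoms: none
Why: Shapiro fragmentation of 3 gives alkenyllithium 11, which adds 1,2 to the strained, highly electrophilic carbonyl of 10 (C-5–C-6 bond), preferentially anti to the C-9 chain. In alkoxide 12 the oxido group rotates outward in the conrotatory 4π opening of the cyclobutene, which puts the cyclohexenyl group inward and delivers the 3-oxidohexatriene 13 with the cis central C-6=C-7 bond that ring closure needs. Ring B then closes by a thermally allowed disrotatory 6π-electrocyclisation between C-9 and C-10, accelerated by the oxido substituent, which creates the quaternary C-10; the closest known reaction type is the two-carbon ring expansion of cyclobutenones to cyclohexenones by alkenyllithium reagents (and the thermal ring expansion of 4-alkenylcyclobutenols). Disrotation places the inward C-10 methyl and the inward C-9 chain cis, but C-9 is planarised again in step 6; C-5 is set by protonation of dienolate 14 from the α-face, anti to the axial C-10 and C-4 methyls, and stays correctable because it is α to the C-6 ketone. Nothing in the step controls C-10 in absolute terms, so 15 is racemic and the absolute configuration is fixed in step 7. The step needs 1,2-addition instead of enolisation (secured by ring strain and by the antiaromatic character of a cyclobutadienolate) and outward rotation of O− (an electronic preference that should outweigh the steric cost of an inward carbon group).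

Step 6
Reactants: 15 (±)-(1S*,4aS*,8aR*)-1-[2-(benzyloxy)ethyl]-2,5,5,8a-tetramethyl-4a,5,6,7,8,8a-hexahydronaphthalen-4(1H)-one
Product: 17 (±)-(4aS*,8aS*)-1-[2-(benzyloxy)ethyl]-2,5,5,8a-tetramethyl-4a,5,6,7,8,8a-hexahydronaphthalen-4(3H)-one, via potassium dienolate 16 (not isolated)
Conditions: t-BuOK (3 equiv), t-BuOH–THF, 23 °C; inverse quench into 10% aq AcOH, 0 °C
Reagents that add atoms: none
Why: Deconjugation via the extended enolate: reversible deprotonation by tert-butoxide should funnel 15 into the linear dienolate 16 (C-8=C-9 tetrasubstituted and endocyclic, favoured over the exocyclic alternative), kinetic protonation of which at the α-carbon C-7 gives the β,γ-enone, while C-9 is planarised and C-5, still α to the ketone, equilibrates to the trans-fused 5α-H form.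

Step 7
Reactants: 17 (±)-(4aS*,8aS*)-1-[2-(benzyloxy)ethyl]-2,5,5,8a-tetramethyl-4a,5,6,7,8,8a-hexahydronaphthalen-4(3H)-one
Product: 18 (4R,4aS,8aS)-1-[2-(benzyloxy)ethyl]-2,5,5,8a-tetramethyl-3,4,4a,5,6,7,8,8a-octahydronaphthalen-4-ol
Conditions: (S)-2-methyl-CBS-oxazaborolidine (0.15 equiv), BH3·SMe2 (0.6 equiv), THF, −30 °C; MeOH
Reagents that add atoms: none
Why: Corey–Bakshi–Shibata reduction run as a kinetic resolution: with C-5 as the large and C-7 as the small flank, the (S)-catalyst delivers hydride to the open α-face of the (4aS,8aS)-ketone (matched, giving the 6β-alcohol of (R) configuration), whereas in the mirror-image ketone the same catalyst demands the β-face that the axial C-4 and C-10 methyls block, so that enantiomer should remain as ketone and is removed by chromatography; this step fixes C-10 and C-5 in absolute terms.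

Step 8
Reactants: 18 (4R,4aS,8aS)-1-[2-(benzyloxy)ethyl]-2,5,5,8a-tetramethyl-3,4,4a,5,6,7,8,8a-octahydronaphthalen-4-ol
Product: 20 O-{(4R,4aS,8aS)-1-[2-(benzyloxy)ethyl]-2,5,5,8a-tetramethyl-3,4,4a,5,6,7,8,8a-octahydronaphthalen-4-yl} S-methyl carbonodithioate, via sodium xanthate 19 (not isolated)
Conditions: NaH, imidazole (cat.), THF, 0 → 50 °C; CS2; then MeI, 23 °C
Reagents that add atoms: carbon disulfide, S=C=S; iodomethane, CI
Why: The alkoxide of the hindered axial alcohol adds to the small electrophile CS2 and the xanthate salt 19 is S-methylated, the standard entry to Barton–McCombie deoxygenation.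

Step 9
Reactants: 20 O-alkyl S-methyl xanthate of 18
Product: 21 (4aS,8aS)-1-[2-(benzyloxy)ethyl]-2,5,5,8a-tetramethyl-3,4,4a,5,6,7,8,8a-octahydronaphthalene
Conditions: Bu3SnH, AIBN (cat.), toluene, 110 °C
Reagents that add atoms: none
Why: Barton–McCombie deoxygenation: Bu3Sn• adds to the thiocarbonyl, β-scission gives the secondary C-6 radical and hydrogen transfer from Bu3SnH (kept concentrated to outrun homoallyl–cyclopropylcarbinyl rearrangement) leaves CH2, so no stereocentre is involved.

Step 10
Reactants: 21 (4aS,8aS)-1-[2-(benzyloxy)ethyl]-2,5,5,8a-tetramethyl-3,4,4a,5,6,7,8,8a-octahydronaphthalene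
Product: 22 2-[(4aS,8aS)-2,5,5,8a-tetramethyl-3,4,4a,5,6,7,8,8a-octahydronaphthalen-1-yl]ethan-1-ol
Conditions: H2 (1 atm), Pd/C, EtOAc, 23 °C
Reagents that add atoms: none
Why: Hydrogenolysis of the benzyl ether over palladium on carbon; the tetrasubstituted C-8=C-9 alkene flanked by the quaternary C-10 is too hindered to be hydrogenated under these conditions.

Step 11
Reactants: 22 2-[(4aS,8aS)-2,5,5,8a-tetramethyl-3,4,4a,5,6,7,8,8a-octahydronaphthalen-1-yl]ethan-1-ol
Product: 23 (4aS,8aS)-1-(2-iodoethyl)-2,5,5,8a-tetramethyl-3,4,4a,5,6,7,8,8a-octahydronaphthalene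
Conditions: I2, PPh3, imidazole, CH2Cl2, 0 → 23 °C
Reagents that add atoms: iodine, II
Why: Appel-type iodination: the alcohol is activated as an alkoxyphosphonium ion and displaced by iodide in an SN2 reaction at the primary carbon.

Step 12
Reactants: 24 furan-3-carbaldehyde
Product: 25 (1R)-1-(furan-3-yl)but-3-en-1-ol
Conditions: allyltributylstannane, Ti(OiPr)4 (10 mol %), (R)-BINOL (20 mol %), 4 Å molecular sieves, CH2Cl2, −20 °C
Reagents that add atoms: allyltributylstannane, C=CC[Sn](CCCC)(CCCC)CCCC
Why: Keck allylation: the chiral titanium–BINOL Lewis acid activates the aldehyde and directs allyl transfer from tin to its Re face, which sets the (R)-carbinol stereocentre of the side chain.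

Step 13
Reactants: 25 (1R)-1-(furan-3-yl)but-3-en-1-ol
Product: 26 (1R)-1-(furan-3-yl)but-3-en-1-yl prop-2-enoate
Conditions: acryloyl chloride, Et3N, DMAP (cat.), CH2Cl2, 0 °C
Reagents that add atoms: acryloyl chloride, C=CC(=O)Cl
Why: DMAP-catalysed O-acylation of the secondary alcohol, which does not touch the stereocentre.

Step 14
Reactants: 26 (1R)-1-(furan-3-yl)but-3-en-1-yl prop-2-enoate
Product: 27 (6R)-6-(furan-3-yl)-5,6-dihydro-2H-pyran-2-one
Conditions: second-generation Grubbs catalyst RuCl2(H2IMes)(PCy3)(=CHPh) (5 mol %), CH2Cl2 (0.005 M), 40 °C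
Reagents that add atoms: none
Why: Ring-closing metathesis between the acrylate and the terminal alkene expels ethylene and closes the α,β-unsaturated δ-lactone, a temporary ring in which the ester carbon and the ring CH2 are necessarily cis on the double bond.

Step 15
Reactants: 27 (6R)-6-(furan-3-yl)-5,6-dihydro-2H-pyran-2-one
Product: 28 (6R)-6-(furan-3-yl)-3-iodo-5,6-dihydro-2H-pyran-2-one
Conditions: I2, pyridine, DMAP (cat.), CH2Cl2, 0 → 23 °C
Reagents that add atoms: iodine, II
Why: α-Iodination of the enoate by the pyridine-mediated addition–elimination sequence (conjugate addition of pyridine, iodination of the enolate, loss of pyridinium) gives the vinyl iodide for cross-coupling without touching the furan.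

Step 16
Reactants: 23 (4aS,8aS)-1-(2-iodoethyl)-2,5,5,8a-tetramethyl-3,4,4a,5,6,7,8,8a-octahydronaphthalene; 28 (6R)-6-(furan-3-yl)-3-iodo-5,6-dihydro-2H-pyran-2-one
Product: 30 (6R)-6-(furan-3-yl)-3-{2-[(4aS,8aS)-2,5,5,8a-tetramethyl-3,4,4a,5,6,7,8,8a-octahydronaphthalen-1-yl]ethyl}-5,6-dihydro-2H-pyran-2-one, via alkylzinc iodide 29 (not isolated)
Conditions: Zn dust (activated with BrCH2CH2Br and Me3SiCl), DMA, 40 °C; then 28, Pd2(dba)3 (2.5 mol %), P(2-furyl)3 (10 mol %), THF–DMA, 23 °C
Reagents that add atoms: none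
Why: Negishi coupling: zinc inserts into the primary C–I bond to give alkylzinc iodide 29, which, after oxidative addition of the α-iodo enoate to zerovalent palladium, transmetalates and reductively eliminates to form the sp3–sp2 bond between the two halves; the lactone ester and both sets of stereocentres are inert to the organozinc.

Step 17
Reactants: 30 (6R)-6-(furan-3-yl)-3-{2-[(4aS,8aS)-2,5,5,8a-tetramethyl-3,4,4a,5,6,7,8,8a-octahydronaphthalen-1-yl]ethyl}-5,6-dihydro-2H-pyran-2-one
Product: 31 (2Z,5R)-5-(furan-3-yl)-2-{2-[(4aS,8aS)-2,5,5,8a-tetramethyl-3,4,4a,5,6,7,8,8a-octahydronaphthalen-1-yl]ethyl}pent-2-ene-1,5-diol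
Conditions: i-Bu2AlH (4 equiv), CH2Cl2, −78 → 0 °C; aq potassium sodium tartrate
Reagents that add atoms: none
Why: Excess i-Bu2AlH reduces the unsaturated lactone through the lactol and the (Z)-enal to the allylic alcohol (1,2-reduction), opening the temporary ring so that the hydroxymethyl group stays cis to the CH2 that leads to the carbinol, which gives the (Z)-trisubstituted alkene as a single isomer.

Step 18
Reactants: 31 (2Z,5R)-5-(furan-3-yl)-2-{2-[(4aS,8aS)-2,5,5,8a-tetramethyl-3,4,4a,5,6,7,8,8a-octahydronaphthalen-1-yl]ethyl}pent-2-ene-1,5-diol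
Product: 33 5-hydroxy-4-[(1R,3Z)-1-hydroxy-4-(hydroxymethyl)-6-[(4aS,8aS)-2,5,5,8a-tetramethyl-3,4,4a,5,6,7,8,8a-octahydronaphthalen-1-yl]hex-3-en-1-yl]furan-2(5H)-one, via furan endoperoxide 32 (not isolated)
Conditions: O2, hν (visible), 5,10,15,20-tetraphenylporphyrin (cat.), i-Pr2NEt, CH2Cl2, −78 → 23 °C
Reagents that add atoms: oxygen, O=O
Why: Singlet oxygen adds [4+2] to the furan at −78 °C (much faster than the ene reaction with the hindered tri- and tetrasubstituted alkenes) to give endoperoxide 32, and the hindered amine removes the less hindered bridgehead proton remote from the substituent, so that the carbonyl appears there and the 4-substituted 5-hydroxybutenolide results.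

Step 19
Reactants: 33 5-hydroxybutenolide from step 18
Product: 35 4-[(1R,3Z)-1-hydroxy-4-(hydroxymethyl)-6-[(4aS,8aS)-2,5,5,8a-tetramethyl-3,4,4a,5,6,7,8,8a-octahydronaphthalen-1-yl]hex-3-en-1-yl]furan-2(5H)-one (the target), via sodium hydroxy carboxylate 34 (not isolated)
Conditions: NaBH4, EtOH, 0 °C; then 1 M HCl to pH 3
Reagents that add atoms: none
Why: The hydroxybutenolide reacts through its ring-opened aldehyde carboxylate, borohydride reduces the aldehyde to give hydroxy carboxylate 34 and acidification closes the butenolide with CH2 at C-5 of the lactone, the conjugated lactone itself being left alone at 0 °C.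

**Compound list**
1 | 2,2,6-trimethylcyclohexanone (racemic) | CC1CCCC(C)(C)C1=O | starting material
2 | 2,4,6-triisopropylbenzenesulfonohydrazide | CC(C)c1cc(C(C)C)c(S(=O)(=O)NN)c(C(C)C)c1 | starting material
3 | N'-(2,2,6-trimethylcyclohexylidene)-2,4,6-triisopropylbenzenesulfonohydrazide (N–N syn to C-6) | CC1CCCC(C)(C)/C1=N/NS(=O)(=O)c1c(C(C)C)cc(C(C)C)cc1C(C)C | intermediate
4 | 4-(benzyloxy)butanoic acid | OC(=O)CCCOCc1ccccc1 | starting material
5 | 4-(benzyloxy)butanoyl chloride | ClC(=O)CCCOCc1ccccc1 | intermediate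
6 | ethoxyacetylene (ethoxyethyne) | CCOC#C | starting material
7 | 4-(benzyloxy)but-1-en-1-one (2-(benzyloxy)ethylketene) | O=C=CCCOCc1ccccc1 | intermediate (not isolated)
8 | (±)-4-[2-(benzyloxy)ethyl]-3-ethoxycyclobut-2-en-1-one | CCOC1=CC(=O)C1CCOCc1ccccc1 | intermediate
9 | lithium 4-[2-(benzyloxy)ethyl]-3-ethoxy-1-methylcyclobut-2-en-1-olate (racemic, diastereomer mixture) | CCOC1=CC(C)(O[Li])C1CCOCc1ccccc1 | intermediate (not isolated)
10 | (±)-4-[2-(benzyloxy)ethyl]-3-methylcyclobut-2-en-1-one | CC1=CC(=O)C1CCOCc1ccccc1 | intermediate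
11 | (2,6,6-trimethylcyclohex-1-en-1-yl)lithium | [Li]C1=C(C)CCCC1(C)C | intermediate (not isolated)
12 | lithium 4-[2-(benzyloxy)ethyl]-3-methyl-1-(2,6,6-trimethylcyclohex-1-en-1-yl)cyclobut-2-en-1-olate (racemic; O cis to the side chain) | [Li]O[C@@]1(C=C(C)[C@@H]1CCOCc1ccccc1)C1=C(C)CCCC1(C)C | intermediate (not isolated)
13 | lithium (1E,3Z)-6-(benzyloxy)-3-methyl-1-(2,6,6-trimethylcyclohex-1-en-1-yl)hexa-1,3-dien-1-olate | [Li]O/C(=C/C(C)=C\CCOCc1ccccc1)C1=C(C)CCCC1(C)C | intermediate (not isolated)
14 | lithium 1-[2-(benzyloxy)ethyl]-2,5,5,8a-tetramethyl-1,5,6,7,8,8a-hexahydronaphthalen-4-olate (racemic; side chain cis to the angular methyl) | CC1=CC(O[Li])=C2C(C)(C)CCC[C@]2(C)[C@H]1CCOCc1ccccc1 | intermediate (not isolated)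
15 | (±)-(1S*,4aS*,8aR*)-1-[2-(benzyloxy)ethyl]-2,5,5,8a-tetramethyl-4a,5,6,7,8,8a-hexahydronaphthalen-4(1H)-one (7-en-6-one, 5α-H) | CC1=CC(=O)[C@H]2C(C)(C)CCC[C@]2(C)[C@H]1CCOCc1ccccc1 | intermediate
16 | potassium (4aS*,8aS*)-1-[2-(benzyloxy)ethyl]-2,5,5,8a-tetramethyl-4a,5,6,7,8,8a-hexahydronaphthalen-4-olate (racemic linear dienolate) | CC1=C(CCOCc3ccccc3)[C@@]2(C)CCCC(C)(C)[C@@H]2C(O[K])=C1 | intermediate (not isolated)
17 | (±)-(4aS*,8aS*)-1-[2-(benzyloxy)ethyl]-2,5,5,8a-tetramethyl-4a,5,6,7,8,8a-hexahydronaphthalen-4(3H)-one (8-en-6-one, trans-fused) | CC1=C(CCOCc3ccccc3)[C@@]2(C)CCCC(C)(C)[C@@H]2C(=O)C1 | intermediate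
18 | (4R,4aS,8aS)-1-[2-(benzyloxy)ethyl]-2,5,5,8a-tetramethyl-3,4,4a,5,6,7,8,8a-octahydronaphthalen-4-ol (6β-alcohol) | CC1=C(CCOCc3ccccc3)[C@@]2(C)CCCC(C)(C)[C@@H]2[C@H](O)C1 | intermediate
19 | sodium O-{(4R,4aS,8aS)-1-[2-(benzyloxy)ethyl]-2,5,5,8a-tetramethyl-3,4,4a,5,6,7,8,8a-octahydronaphthalen-4-yl} carbonodithioate | CC1=C(CCOCc3ccccc3)[C@@]2(C)CCCC(C)(C)[C@@H]2[C@H](OC(=S)S[Na])C1 | intermediate (not isolated)
20 | O-{(4R,4aS,8aS)-1-[2-(benzyloxy)ethyl]-2,5,5,8a-tetramethyl-3,4,4a,5,6,7,8,8a-octahydronaphthalen-4-yl} S-methyl carbonodithioate | CC1=C(CCOCc3ccccc3)[C@@]2(C)CCCC(C)(C)[C@@H]2[C@H](OC(=S)SC)C1 | intermediate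
21 | (4aS,8aS)-1-[2-(benzyloxy)ethyl]-2,5,5,8a-tetramethyl-3,4,4a,5,6,7,8,8a-octahydronaphthalene | CC1=C(CCOCc3ccccc3)[C@@]2(C)CCCC(C)(C)[C@@H]2CC1 | intermediate
22 | 2-[(4aS,8aS)-2,5,5,8a-tetramethyl-3,4,4a,5,6,7,8,8a-octahydronaphthalen-1-yl]ethan-1-ol | CC1=C(CCO)[C@@]2(C)CCCC(C)(C)[C@@H]2CC1 | intermediate
23 | (4aS,8aS)-1-(2-iodoethyl)-2,5,5,8a-tetramethyl-3,4,4a,5,6,7,8,8a-octahydronaphthalene | CC1=C(CCI)[C@@]2(C)CCCC(C)(C)[C@@H]2CC1 | intermediate
24 | furan-3-carbaldehyde | O=Cc1ccoc1 | starting material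
25 | (1R)-1-(furan-3-yl)but-3-en-1-ol | C=CC[C@@H](O)c1ccoc1 | intermediate
26 | (1R)-1-(furan-3-yl)but-3-en-1-yl prop-2-enoate | C=CC[C@@H](OC(=O)C=C)c1ccoc1 | intermediate
27 | (6R)-6-(furan-3-yl)-5,6-dihydro-2H-pyran-2-one | O=C1C=CC[C@@H](O1)c1ccoc1 | intermediate
28 | (6R)-6-(furan-3-yl)-3-iodo-5,6-dihydro-2H-pyran-2-one | O=C1C(I)=CC[C@@H](O1)c1ccoc1 | intermediate
29 | {2-[(4aS,8aS)-2,5,5,8a-tetramethyl-3,4,4a,5,6,7,8,8a-octahydronaphthalen-1-yl]ethyl}zinc iodide | CC1=C(CC[Zn]I)[C@@]2(C)CCCC(C)(C)[C@@H]2CC1 | intermediate (not isolated)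
30 | (6R)-6-(furan-3-yl)-3-{2-[(4aS,8aS)-2,5,5,8a-tetramethyl-3,4,4a,5,6,7,8,8a-octahydronaphthalen-1-yl]ethyl}-5,6-dihydro-2H-pyran-2-one | CC1=C(CCC3=CC[C@@H](OC3=O)c4ccoc4)[C@@]2(C)CCCC(C)(C)[C@@H]2CC1 | intermediate
31 | (2Z,5R)-5-(furan-3-yl)-2-{2-[(4aS,8aS)-2,5,5,8a-tetramethyl-3,4,4a,5,6,7,8,8a-octahydronaphthalen-1-yl]ethyl}pent-2-ene-1,5-diol | CC1=C(CC/C(=C/C[C@@H](O)c3ccoc3)CO)[C@@]2(C)CCCC(C)(C)[C@@H]2CC1 | intermediate
32 | 2,5-endoperoxide of the furan ring of 31 (2,3,7-trioxabicyclo[2.2.1]hept-5-ene, mixture of diastereomers) | CC1=C(CC/C(=C/C[C@@H](O)C3=CC4OOC3O4)CO)[C@@]2(C)CCCC(C)(C)[C@@H]2CC1 | intermediate (not isolated)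
33 | 5-hydroxy-4-[(1R,3Z)-1-hydroxy-4-(hydroxymethyl)-6-[(4aS,8aS)-2,5,5,8a-tetramethyl-3,4,4a,5,6,7,8,8a-octahydronaphthalen-1-yl]hex-3-en-1-yl]furan-2(5H)-one (mixture of C-5 epimers) | CC1=C(CC/C(=C/C[C@@H](O)C3=CC(=O)OC3O)CO)[C@@]2(C)CCCC(C)(C)[C@@H]2CC1 | intermediate
34 | sodium (2E,4R,6Z)-4-hydroxy-3,7-bis(hydroxymethyl)-9-[(4aS,8aS)-2,5,5,8a-tetramethyl-3,4,4a,5,6,7,8,8a-octahydronaphthalen-1-yl]nona-2,6-dienoate | CC1=C(CC/C(=C/C[C@@H](O)/C(CO)=C/C(=O)[O-])CO)[C@@]2(C)CCCC(C)(C)[C@@H]2CC1.[Na+] | intermediate (not isolated)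
35 | 4-[(1R,3Z)-1-hydroxy-4-(hydroxymethyl)-6-[(4aS,8aS)-2,5,5,8a-tetramethyl-3,4,4a,5,6,7,8,8a-octahydronaphthalen-1-yl]hex-3-en-1-yl]furan-2(5H)-one (CNP0224983.2) | CC1=C(CC/C(=C/C[C@@H](O)C2=CC(=O)OC2)CO)[C@@]2(C)CCCC(C)(C)[C@@H]2CC1 | target

**Step count and risks**
Total step count: 19. Longest linear sequence: 14 steps (from 4 to 35: steps 2–11 and 16–19).

Steps most likely to fail:

- **Step 5.** The hindered alkenyllithium may act as a base instead of adding to the carbonyl. The ring closure of trienolate 13 may also be slow, because both termini carry an inward carbon group, so that protonation on work-up returns open-chain ketone instead of the bicyclic enone. Fallback, setting out from 10 and 3 and returning at 15: heating 10 with N,O-dimethylhydroxylamine in toluene opens the cyclobutenone thermally to the vinylketene (chain rotating outward) and traps it as the Weinreb amide (3E)-6-(benzyloxy)-N-methoxy-N,3-dimethylhex-3-enamide F1. Acylation of 11 (from 3 as in step 5) with F1 gives the dienone (3E)-6-(benzyloxy)-3-methyl-1-(2,6,6-trimethylcyclohex-1-en-1-yl)hex-3-en-1-one F2. Ring B is then closed by a Lewis acid-induced cationic cyclisation (MeAlCl2, CH2Cl2, −78 → 0 °C), in which the trisubstituted alkene attacks C-10 of the activated enone through C-9 and a proton is lost. This should give (±)-15; any (±)-17 formed is the product of step 6 anyway.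

- **Step 7.** The rate difference between the two enantiomers may be too small, for example through background reduction by uncomplexed borane, which would leave the alcohol with insufficient enantiomeric purity. Fallback, setting out from 17 and returning at 18: reduction of 17 with NaBH4 (MeOH, 0 °C, α-face attack) gives the racemic 6β-alcohol (±)-(4R*,4aS*,8aS*)-1-[2-(benzyloxy)ethyl]-2,5,5,8a-tetramethyl-3,4,4a,5,6,7,8,8a-octahydronaphthalen-4-ol F4. Its enantiomers are separated by preparative chromatography on a chiral stationary phase (cellulose tris(3,5-dimethylphenylcarbamate)); the (4R,4aS,8aS)-enantiomer is 18.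

- **Step 6.** Deprotonation may occur at the C-8 methyl (exocyclic dienolate), or the β,γ-enone may reconjugate during quench and purification, so that 15 or an exocyclic isomer is returned. Fallback, setting out from 15 and returning at 17: under thermodynamic acid conditions (isopropenyl acetate, TsOH cat., reflux) 15 is converted into the linear dienol acetate (±)-(4aS*,8aS*)-1-[2-(benzyloxy)ethyl]-2,5,5,8a-tetramethyl-4a,5,6,7,8,8a-hexahydronaphthalen-4-yl acetate F3. The acetate is cleaved with MeLi (2 equiv, Et2O, −78 °C) to the lithium dienolate alone, which is protonated at C-7 with AcOH at −78 °C to give 17.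

**Further compounds**
F1 | step 5 | (3E)-6-(benzyloxy)-N-methoxy-N,3-dimethylhex-3-enamide | CON(C)C(=O)C/C(C)=C/CCOCc1ccccc1
F2 | step 5 | (3E)-6-(benzyloxy)-3-methyl-1-(2,6,6-trimethylcyclohex-1-en-1-yl)hex-3-en-1-one | CC1=C(C(=O)C/C(C)=C/CCOCc2ccccc2)C(C)(C)CCC1
F3 | step 6 | (±)-(4aS*,8aS*)-1-[2-(benzyloxy)ethyl]-2,5,5,8a-tetramethyl-4a,5,6,7,8,8a-hexahydronaphthalen-4-yl acetate | CC1=C(CCOCc3ccccc3)[C@@]2(C)CCCC(C)(C)[C@@H]2C(OC(C)=O)=C1
F4 | step 7 | (±)-(4R*,4aS*,8aS*)-1-[2-(benzyloxy)ethyl]-2,5,5,8a-tetramethyl-3,4,4a,5,6,7,8,8a-octahydronaphthalen-4-ol (racemic form of 18) | CC1=C(CCOCc3ccccc3)[C@@]2(C)CCCC(C)(C)[C@@H]2[C@H](O)C1
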